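**Retrosynthetic overview**
- Feature: in ring B (the methyl benzoate ring) the oxygen of the depside ester is bonded to C4, which lies between the methyl-bearing C3 and C5 and opposite the CO2Me carbon C1. In ring A the acyl carbon on C1 is wedged between the C6 methyl and the C2 hydroxyl, so both partners resist esterification from the acyl side.
- Key disconnection: the aryl–oxygen bond at C4 of ring B, made with reversed polarity by ligand coupling of the ring A carboxylate on a ring B aryl(2,4,6-trimethoxyphenyl)iodonium tosylate. The last step frees the C2 hydroxyl of ring B from its acetate.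
- Ring A acid: atraric acid, chlorination at its single free ring position, then acylium-type hydrolysis of the hindered methyl ester.
- Ring B iodonium salt: 2,4,5-trimethylphenol, ortho carboxylation, methyl ester, acetate, iodination of the last C–H, oxidation and coupling with 1,3,5-trimethoxybenzene.
- No ring is formed; both benzene rings are bought and only joined.

Key step: step 8

Remark: the target has no stereocentre, so no stereocontrol is needed. Ring A is numbered from the carbon that bears the depside carbonyl (C2 hydroxyl, C3 methyl, C4 hydroxyl, C5 chlorine, C6 methyl). Ring B is numbered from the carbon that bears CO2Me (C2 hydroxyl, C3 methyl, C4 ester oxygen, C5 and C6 methyls).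

**Route**

Step 1
Reactants: 1 methyl 2,4-dihydroxy-3,6-dimethylbenzoate (atraric acid)
Product: 2 methyl 3-chloro-4,6-dihydroxy-2,5-dimethylbenzoate
Conditions: SO2Cl2 (1.05 equiv), Et2O/CH2Cl2, 0 °C to rt
Reagents that add atoms: sulfuryl chloride, ClS(Cl)(=O)=O
Why: Electrophilic aromatic chlorination with SO2Cl2 should go to the only unsubstituted ring carbon, which is ortho to one hydroxyl and para to the other, and one equivalent at low temperature should prevent ipso chlorination of the fully substituted product.

Step 2
Reactants: 2 methyl 3-chloro-4,6-dihydroxy-2,5-dimethylbenzoate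
Product: 3 3-chloro-4,6-dihydroxy-2,5-dimethylbenzoic acid
Conditions: conc. H2SO4, 0 °C to rt; poured onto ice, cold extraction
Reagents that add atoms: water, O
Why: Acid hydrolysis by the unimolecular acylium mechanism: the di-ortho-substituted, electron-rich benzoate should ionise in cold concentrated H2SO4 to an acylium ion that water captures on quenching, which avoids both the blocked tetrahedral pathway of saponification and the hot conditions under which β-resorcylic acids lose CO2, and the fully substituted ring cannot be sulfonated.

Step 3
Reactants: 4 2,4,5-trimethylphenol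
Product: 5 2-hydroxy-3,5,6-trimethylbenzoic acid
Conditions: K2CO3 (anhydrous, 3 equiv), CO2 (60 bar), 175 °C, autoclave; then HCl (aq)
Reagents that add atoms: carbon dioxide, O=C=O
Why: Kolbe–Schmitt carboxylation of the potassium phenoxide should take place at C6 of the phenol, the only free ortho position (the para position carries a methyl group), and the chelated salicylate is the stable product.

Step 4
Reactants: 5 2-hydroxy-3,5,6-trimethylbenzoic acid
Product: 6 methyl 2-hydroxy-3,5,6-trimethylbenzoate
Conditions: MeI (1.2 equiv), KHCO3 (1.2 equiv), DMF, rt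
Reagents that add atoms: iodomethane, CI
Why: SN2 O-methylation of the carboxylate is not slowed by the two ortho substituents that would block a Fischer esterification, and KHCO3 is too weak a base to ionise the hydrogen-bonded phenol.

Step 5
Reactants: 6 methyl 2-hydroxy-3,5,6-trimethylbenzoate
Product: 7 methyl 2-acetoxy-3,5,6-trimethylbenzoate
Conditions: Ac2O (3 equiv), DMAP (0.1 equiv), pyridine, 60 °C
Reagents that add atoms: acetic anhydride, CC(=O)OC(C)=O
Why: DMAP-catalysed acetylation (nucleophilic catalysis through the N-acetylpyridinium ion) should overcome the hydrogen bond to the ester and the flanking methyl group, and the acetate shields the phenol from the iodine electrophile, the peracid and the iodonium centre of the later steps.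

Step 6
Reactants: 7 methyl 2-acetoxy-3,5,6-trimethylbenzoate
Product: 8 methyl 2-acetoxy-4-iodo-3,5,6-trimethylbenzoate
Conditions: NIS (1.2 equiv), CF3SO3H (0.5 equiv), CH2Cl2, 0 °C to rt, dark
Reagents that add atoms: N-iodosuccinimide, O=C1CCC(=O)N1I
Why: Electrophilic aromatic iodination with acid-activated NIS should occur at C4, the only ring C–H, which is activated by its two ortho methyl groups, while the ester, twisted out of conjugation by its two ortho neighbours, deactivates mainly by induction and the acetate cannot undergo Fries rearrangement because its ortho and para positions are filled.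

Step 7
Reactants: 8 methyl 2-acetoxy-4-iodo-3,5,6-trimethylbenzoate; 9 1,3,5-trimethoxybenzene
Product: 11 [3-acetoxy-4-(methoxycarbonyl)-2,5,6-trimethylphenyl](2,4,6-trimethoxyphenyl)iodonium tosylate, via hydroxy(tosyloxy)iodoarene 10 (not isolated)
Conditions: mCPBA (1.1 equiv), TsOH·H2O (1.05 equiv), MeCN, 77 °C; then 9 (1.05 equiv), 77 °C to rt; precipitation with Et2O
Reagents that add atoms: p-toluenesulfonic acid, Cc1ccc(cc1)S(=O)(=O)O; mCPBA, OOC(=O)c1cccc(Cl)c1 (its oxygen is held in 10 only)
Why: Peracid oxidation of the iodoarene in the presence of TsOH should give the hydroxy(tosyloxy)iodoarene 10, whose electrophilic trivalent iodine is attacked by the very electron-rich arene 9 (electrophilic aromatic substitution at one of its three equivalent C–H positions) to give the unsymmetrical diaryliodonium tosylate, a one-pot sequence that tolerates two ortho methyl groups on the iodoarene.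

Step 8
Reactants: 3 3-chloro-4,6-dihydroxy-2,5-dimethylbenzoic acid; 11 [3-acetoxy-4-(methoxycarbonyl)-2,5,6-trimethylphenyl](2,4,6-trimethoxyphenyl)iodonium tosylate
Product: 14 methyl 2-acetoxy-4-[(3-chloro-4,6-dihydroxy-2,5-dimethylbenzoyl)oxy]-3,5,6-trimethylbenzoate, via potassium carboxylate 12 (not isolated), via trivalent iodine carboxylate 13 (not isolated)
Conditions: 3, KOC(CH3)3 (1.0 equiv), THF, 0 °C to rt; evaporation; 11 (1.2 equiv), toluene, 100 °C, Ar
Reagents that add atoms: potassium tert-butoxide, CC(C)(C)[O-].[K+] (its potassium is held in 12 only)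
Why: Tosylate on the trivalent iodine of 11 is displaced by the preformed potassium carboxylate 12, and the resulting T-shaped iodane 13 collapses by ipso ligand coupling that delivers the carboxylate oxygen to C4 of ring B and expels 2-iodo-1,3,5-trimethoxybenzene, which is the known metal-free O-arylation of carboxylic acids by diaryliodonium salts. The bond is made on the aryl side, so no tetrahedral intermediate has to form at the ring A acyl carbon between the C6 methyl and the C2 hydroxyl, and neither aryl group on iodine has an ortho hydrogen, so no aryne path exists. No ring is closed and no stereocentre is formed. Aryl selectivity is needed and should come from ring B being both more electron-poor (para CO2Me, meta acetoxy) and flanked by two ortho methyls, while the electron-rich trimethoxyphenyl group stays on iodine as the dummy. Selectivity for the carboxylate over the two phenols is also needed and should come from the single equivalent of base (only the far more acidic carboxyl is ionised), from the hydrogen bond that ties up the C2 hydroxyl of ring A, and from the chlorine and methyl that flank its C4 hydroxyl.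

Step 9
Reactants: 14 methyl 2-acetoxy-4-[(3-chloro-4,6-dihydroxy-2,5-dimethylbenzoyl)oxy]-3,5,6-trimethylbenzoate
Product: 15 methyl 4-[(3-chloro-4,6-dihydroxy-2,5-dimethylbenzoyl)oxy]-2-hydroxy-3,5,6-trimethylbenzoate (CNP0198502.0)
Conditions: NH4OAc (10 equiv), MeOH/H2O (4:1), rt to 40 °C
Reagents that add atoms: none
Why: Mild NH4OAc-mediated methanolysis (transesterification) should cleave the aryl acetate, the smallest and most electrophilic acyl group, while the depside carbonyl is shielded by the C6 methyl and C2 hydroxyl of ring A and by the C3 and C5 methyls of ring B and is deactivated by its ortho and para hydroxyl donors, and exchange at the methyl ester is degenerate in methanol.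

**Compound list**

1 | methyl 2,4-dihydroxy-3,6-dimethylbenzoate (atraric acid) | COC(=O)c1c(C)cc(O)c(C)c1O | starting material
2 | methyl 3-chloro-4,6-dihydroxy-2,5-dimethylbenzoate | COC(=O)c1c(C)c(Cl)c(O)c(C)c1O | intermediate
3 | 3-chloro-4,6-dihydroxy-2,5-dimethylbenzoic acid | OC(=O)c1c(C)c(Cl)c(O)c(C)c1O | intermediate
4 | 2,4,5-trimethylphenol | Cc1cc(C)c(O)cc1C | starting material
5 | 2-hydroxy-3,5,6-trimethylbenzoic acid | OC(=O)c1c(C)c(C)cc(C)c1O | intermediate
6 | methyl 2-hydroxy-3,5,6-trimethylbenzoate | COC(=O)c1c(C)c(C)cc(C)c1O | intermediate
7 | methyl 2-acetoxy-3,5,6-trimethylbenzoate | COC(=O)c1c(C)c(C)cc(C)c1OC(C)=O | intermediate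
8 | methyl 2-acetoxy-4-iodo-3,5,6-trimethylbenzoate | COC(=O)c1c(C)c(C)c(I)c(C)c1OC(C)=O | intermediate
9 | 1,3,5-trimethoxybenzene | COc1cc(OC)cc(OC)c1 | starting material
10 | methyl 2-acetoxy-4-[hydroxy(tosyloxy)iodo]-3,5,6-trimethylbenzoate | COC(=O)c1c(C)c(C)c(I(O)OS(=O)(=O)c2ccc(C)cc2)c(C)c1OC(C)=O | intermediate
11 | [3-acetoxy-4-(methoxycarbonyl)-2,5,6-trimethylphenyl](2,4,6-trimethoxyphenyl)iodonium tosylate | COC(=O)c1c(C)c(C)c([I+]c2c(OC)cc(OC)cc2OC)c(C)c1OC(C)=O.Cc1ccc(cc1)S(=O)(=O)[O-] | intermediate
12 | potassium 3-chloro-4,6-dihydroxy-2,5-dimethylbenzoate | [K+].[O-]C(=O)c1c(C)c(Cl)c(O)c(C)c1O | intermediate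
13 | [3-acetoxy-4-(methoxycarbonyl)-2,5,6-trimethylphenyl](3-chloro-4,6-dihydroxy-2,5-dimethylbenzoyloxy)(2,4,6-trimethoxyphenyl)iodane | COC(=O)c1c(C)c(C)c(I(OC(=O)c2c(C)c(Cl)c(O)c(C)c2O)c2c(OC)cc(OC)cc2OC)c(C)c1OC(C)=O | intermediate
14 | methyl 2-acetoxy-4-[(3-chloro-4,6-dihydroxy-2,5-dimethylbenzoyl)oxy]-3,5,6-trimethylbenzoate | COC(=O)c1c(C)c(C)c(OC(=O)c2c(C)c(Cl)c(O)c(C)c2O)c(C)c1OC(C)=O | intermediate
15 | methyl 4-[(3-chloro-4,6-dihydroxy-2,5-dimethylbenzoyl)oxy]-2-hydroxy-3,5,6-trimethylbenzoate | COC(=O)c1c(C)c(C)c(OC(=O)c2c(C)c(Cl)c(O)c(C)c2O)c(C)c1O | target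

**Step count**

Total steps: 9. Longest linear sequence: 7 steps (steps 3 to 9, from 2,4,5-trimethylphenol).

**Steps most likely to fail, with fallbacks**

Step 8 (key step). What may go wrong: transfer of the trimethoxyphenyl group in place of ring B, O-arylation at the C4 phenol of ring A in place of the carboxylate, or thermal loss of CO2 from the β-resorcylate salt before ligand coupling. The fallback forms the same ester from the acyl side and sets out from iodide 8. Miyaura borylation of 8 (bis(pinacolato)diboron, Pd(OAc)2, XPhos, KOAc, dioxane, 100 °C; the bulky biaryl phosphine is chosen for the two ortho methyls) should give methyl 2-acetoxy-3,5,6-trimethyl-4-(4,4,5,5-tetramethyl-1,3,2-dioxaborolan-2-yl)benzoate F1. Oxidation of F1 with KHSO5 (as 2KHSO5·KHSO4·K2SO4) in acetone/water at rt should give the phenol methyl 2-acetoxy-4-hydroxy-3,5,6-trimethylbenzoate F2 without loss of the acetate. Acid 3 is then activated with trifluoroacetic anhydride in toluene at rt as 3-chloro-4,6-dihydroxy-2,5-dimethylbenzoic trifluoroacetic anhydride F3, which is not isolated. Its acylium character lets it acylate F2 (the classical depside esterification), and an aqueous NaHCO3 work-up returns any trifluoroacetylated hydroxyl to the free phenol. The route is rejoined at 14. This path must overcome the double hindrance that the main route avoids, so it is the second choice.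

Step 7. What may go wrong: slow oxidation of the electron-poor iodoarene that carries two ortho methyls, and acid-promoted loss of the acetate while hot TsOH and peracid are present together. The fallback separates oxidation from arylation and sets out from 8. Oxidation with NaBO3·4H2O in acetic acid at 45 °C should give the isolable methyl 2-acetoxy-4-(diacetoxyiodo)-3,5,6-trimethylbenzoate F4 under buffered, peracid-free conditions. Ligand exchange of F4 with TsOH·H2O in MeCN at rt should give 10, and addition of 9 at rt should then give the iodonium tosylate, so the route is rejoined at 11.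

Step 6. What may go wrong: sluggish substitution at the last C–H (para to the ester, meta to the acetate, between two methyls), or acid-promoted loss of the acetate followed by oxidation of the freed phenol by the iodine electrophile. The fallback installs the iodine through nitrogen and sets out from 7. Nitration with NO2BF4 in MeCN at 0 °C should give methyl 2-acetoxy-3,5,6-trimethyl-4-nitrobenzoate F5. Hydrogenation (H2, Pd/C (palladium on carbon), EtOAc) should give the aniline methyl 2-acetoxy-4-amino-3,5,6-trimethylbenzoate F6. Diazotisation with NaNO2 and TsOH·H2O in MeCN/water at 10 °C should give 3-acetoxy-4-(methoxycarbonyl)-2,5,6-trimethylbenzenediazonium tosylate F7, which is not isolated and is treated with KI in the same flask (Sandmeyer-type iodination without copper) to return to the route at 8.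

**Further compounds**

F1 | step 8 | methyl 2-acetoxy-3,5,6-trimethyl-4-(4,4,5,5-tetramethyl-1,3,2-dioxaborolan-2-yl)benzoate | COC(=O)c1c(C)c(C)c(B2OC(C)(C)C(C)(C)O2)c(C)c1OC(C)=O
F2 | step 8 | methyl 2-acetoxy-4-hydroxy-3,5,6-trimethylbenzoate | COC(=O)c1c(C)c(C)c(O)c(C)c1OC(C)=O
F3 | step 8 | 3-chloro-4,6-dihydroxy-2,5-dimethylbenzoic trifluoroacetic anhydride | O=C(OC(=O)C(F)(F)F)c1c(C)c(Cl)c(O)c(C)c1O
F4 | step 7 | methyl 2-acetoxy-4-(diacetoxyiodo)-3,5,6-trimethylbenzoate | COC(=O)c1c(C)c(C)c(I(OC(C)=O)OC(C)=O)c(C)c1OC(C)=O
F5 | step 6 | methyl 2-acetoxy-3,5,6-trimethyl-4-nitrobenzoate | COC(=O)c1c(C)c(C)c([N+](=O)[O-])c(C)c1OC(C)=O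
F6 | step 6 | methyl 2-acetoxy-4-amino-3,5,6-trimethylbenzoate | COC(=O)c1c(C)c(C)c(N)c(C)c1OC(C)=O
F7 | step 6 | 3-acetoxy-4-(methoxycarbonyl)-2,5,6-trimethylbenzenediazonium tosylate | COC(=O)c1c(C)c(C)c([N+]#N)c(C)c1OC(C)=O.Cc1ccc(cc1)S(=O)(=O)[O-]
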